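The readings are calculated on assumed constants; scatter was added.

Minutes were my ruler: summer, winter and autumn each ran 4.0 min, and I had the earlier runs to read them against.

| flask | starting complex | incoming ligand | remark | time |
|---|---|---|---|---|
| Wednesday's | 20 mM | 30 mM | run made earlier |  |
| Friday's | 20 mM | 20 mM | run made earlier |  |
| Sunday's | 20 mM | 45 mM | run made earlier |  |
| Monday's | 10 mM | 30 mM | run made earlier |  |
| summer | 20 mM | 30.0 mM | everything together at the start | 4.0 min |
| winter | 20 mM (fed, over 3.0 min) | 30.0 mM | all else is in the flask from the start; the feed brings no volume worth counting | 4.0 min |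
| autumn | 20 mM | 30.0 mM (fed, over 3.0 min) | all else is in the flask from the start; the feed brings no volume worth counting | 4.0 min |

| run | time / min | complex with three exchanged / % | complex with one exchanged / % |
|---|---|---|---|
| Wednesday's | 0.167 | 1.1 | 16.4 |
| Wednesday's | 0.500 | 3.5 | 12.9 |
| Wednesday's | 0.833 | 5.2 | 8.2 |
| Wednesday's | 1.33 | 9.5 | 5.4 |
| Wednesday's | 2.00 | 14.5 | 4.2 |
| Wednesday's | 2.50 | 17.1 | 3.1 |
| Friday's | 0.500 | 0.7 | 13.5 |
| Friday's | 1.00 | 2.6 | 8.8 |
| Friday's | 1.50 | 4.4 | 6.9 |
| Friday's | 2.00 | 6.5 | 5.7 |
| Friday's | 2.50 | 6.9 | 6.0 |
| Friday's | 3.00 | 9.1 | 5.2 |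
| Sunday's | 0.250 | 1.7 | 17.4 |
| Sunday's | 0.417 | 5.6 | 13.0 |
| Sunday's | 0.667 | 10.0 | 8.1 |
| Sunday's | 1.33 | 20.3 | 3.4 |
| Sunday's | 2.00 | 27.0 | 2.0 |
| Sunday's | 3.00 | 34.2 | 2.2 |
| Monday's | 0.667 | 6.8 | 10.5 |
| Monday's | 1.33 | 14.2 | 3.6 |
| Monday's | 2.00 | 20.6 | 2.8 |
| Monday's | 2.50 | 25.8 | 2.6 |
| Monday's | 3.00 | 28.9 | 3.1 |

(standard deviation of a reading: 0.5 percentage points)



* the flask that comes out highest in amount of complex with three exchanged, in percent of the starting complex charged; "all alike" if 1.5 percentage points covers them all (summer / winter / autumn / all alike)
* amount of complex with three exchanged at the end, in percent of the starting complex charged, summer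
* amount of complex with three exchanged at the end, in percent of the starting complex charged, winter
* amount of complex with three exchanged at the end, in percent of the starting complex charged, autumn

The ladder stood in Wednesday's run. By 0.167 min it held 16.4 % of complex with one exchanged against 1.1 % of complex with three exchanged. The complex with one exchanged fell to half that reading by 0.833 min. The complex with three exchanged was still climbing at 2.50 min, at 17.1 %, with 79.8 % of the charge in forms I did not read. So I took the asked time to lie on that climb.

At 3.00 min, Sunday's run held 34.2 % and Friday's 9.1 % of complex with three exchanged, from 45 mM and 20 mM of incoming ligand, which gave 1.63. This is the ligand order, an apparent reaction order: the logarithm of the product ratio between two runs at one time and with one charge of starting complex, divided by the logarithm of their ratio of incoming ligand charged. The same reading in mM, Wednesday's against Monday's at 2.50 min, gave 0.407 for starting complex. Both carry the scatter of the readings.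

A feed over 3.0 min has delivered, averaged over the 4.0 min of the run, a fraction 0.625 of its charge. I therefore reckoned autumn, with its ligand fed, at 0.464 of summer, and winter, with its complex fed, at 0.826 of summer. In this reckoning autumn came lower than winter because 1.63 exceeds 0.407.

The forecast put summer highest, at 22.5 %, with winter at 18.5 % and autumn at 13 %. Its grounds for autumn, its L being the incoming ligand, were “L starves the second-order step for the first two minutes”. Its shares of summer were 0.578 for autumn and 0.822 for winter, so it differed from mine mainly on autumn.

Summer gave 20.6 %, the highest, winter 13.8 % and autumn 10.8 %.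

    complex with two exchanged + incoming ligand → leaving ligand + complex with three exchanged (k = 0.490 L mol⁻¹ s⁻¹)
    starting complex ⇌ dormant form (K = 9.00, k = 0.0600 s⁻¹)
    incoming ligand → decomposed reagent (k = 0.00230 s⁻¹)
    crystals ⇌ leaving ligand, rate k4*(cs4 - [leaving ligand]) while solid is left; crystals form when [leaving ligand] > cs4 (solubility = 0.260 mM, k = 0.970 s⁻¹)
    complex with one exchanged + incoming ligand → leaving ligand + complex with two exchanged (k = 2.30 L mol⁻¹ s⁻¹)
    starting complex + incoming ligand → leaving ligand + complex with one exchanged (k = 1.30 L mol⁻¹ s⁻¹)

Autumn stood at 0.524 of summer against my 0.464, and winter at 0.670 against my 0.826. The neighbouring flask was autumn with 51 mM of incoming ligand instead of 30.0 mM. The ligand order applied to autumn's result gave 25.6 % for c(complex with three exchanged). That flask held 23.6 % at 4.00 min.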